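The operator must decide whether this recipe can stay as it is and how long the flask should stand.

- gamma: free monomer 1.7 M; initiator 5.7 mol%; the very flask that is asked about, followed so far
- flask: free monomer 1.7 M; initiator 5.7 mol%; time 25 min

gamma run (percent of the free monomer charged)

| time / min | monomer in chains / % | free monomer / % |
|---|---|---|
| 1.00 | 25.4 | 63.3 |
| 2.00 | 37.4 | 43.4 |
| 3.00 | 44.1 | 30.4 |
| 4.00 | 48.9 | 22.3 |
| 5.00 | 51.8 | 16.4 |

(standard deviation of a reading: 0.3 percentage points)

- average number of monomer units in a chain (chains begun, living or dead) at 25 min
- part of the free monomer that has reacted at 25 min

- the average divides the monomer in chains by the number of chains begun, living and dead together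
- the earlier runs do not show the number of chains; that part of a forecast is a guess

Work with the fraction left and not with the fraction made, treating the late decay of c(free monomer) as pseudo-first-order. Take the last two readings of the gamma run, 22.3% at 4.00 min and 16.4% at 5.00 min. Between them the late decay constant reads 0.307 /min: that is the logarithm of the ratio of two successive fractions left, divided by the time between them. Between the first two readings it read 0.377 /min, so it is sagging, and any figure carried forward from it is a hopeful one.

Carry it forward anyway. My reckoning leaves 0.0351% of the free monomer at 25 min and gives it a half-life of 2.26 min. That half-life is shorter than 25 min, so keep the charge and the full time, which leaves room for further sag.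

The forecast gives 98.5% reacted and 11 units a chain, the second by its own word a guess. It leaves more free monomer than my reckoning does, and it reasons from the words “Even if the rate keeps sagging”.

The flask gives 99.9% reacted and 10.5 units a chain, with 0.093% of the free monomer left at 25 min.

    free monomer + initiator → living end + monomer in chains (k = 0.0611 /M/s)
    free monomer + living end → monomer in chains + living end, rate k2*[living end]*[free monomer] (k = 0.0607 /M/s)
    free monomer → uncatalysed product (k = 0.00220 /s)
    living end + free monomer → dead end (k = 0.00435 /M/s)

Reckon the late decay constant again, from 2.22% left at 12.5 min to the end: it reads 0.254 /min, less than the gamma reading. Averaged from the charge to 25 min, this flask has 0.279 /min. The neighbour charged with 3.4 mol% of initiator has, over the same span, 0.195 /min, and it holds 0.768% of its free monomer at 25 min.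

The numbers in the tables stem from a simulated flask with made-up constants, noise included.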